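**Plan** (benzofuran numbering: O1, C2, C3, C3a, C4–C7, C7a)

- Retrosynthesis: the phenol is unmasked last; C4–H is traced back to a C4 hydroxyl, the C5 allyl group to an allyl ether on that oxygen (retro-Claisen), and the C3 methyl group to a CH2SO2Ph arm.
- The dihydrofuran ring is then cut at O1–C7a and C3–C3a in one operation, giving a ring A aryne and the alkoxide of an (S)-γ-hydroxy vinyl sulfone.
- Enabling feature: O1 (on C7a) and C3 (on C3a) sit on adjacent ring A carbons, and C4, beside C3a, is ortho to the allyl-bearing C5; a C3a≡C7a aryne with an allyloxy group on C4 therefore orients the annulation and later hands its allyl group to C5.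
- Forward: ring A is made as silyl triflate 9 (steps 1–5), the side chain as sulfone 15 (steps 6–8); step 9 closes the dihydrofuran ring, the only ring formed; steps 10–14 are desulfonylation, Claisen shift, removal of the C4 oxygen and deprotection.
- Stereochemistry: C2 comes from a lipase resolution (step 7) and is carried through unchanged; C3 is set trans to it in the ring closure of step 9.

Key step: step 9

Remark: silyl triflate 9 carries silicon meta to both ether oxygens. With fluoride it releases 3-(allyloxy)-5-(methoxymethoxy)benzyne 17; the carbon that held silicon becomes C7a and the one that held triflate becomes C3a. Compounds 1, 2, 10, 11 and 14 are taken to be catalogue chemicals.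

**Route**

Step 1
Reactants: 1 3-bromo-4,5-dihydroxybenzaldehyde; 2 allyl bromide
Product: 3 3-(allyloxy)-5-bromo-4-hydroxybenzaldehyde
Conditions: NaH (2.2 equiv), DMSO, 20 °C; 2 (1.0 equiv); aq. HCl work-up
Reagents that add atoms: none
Why: Regioselective O-alkylation of a catechol dianion, in which the phenoxide meta to the formyl group is the more nucleophilic one (the other is conjugated to CHO and flanked by bromine), so one equivalent of 2 should allylate O5 only.

Step 2
Reactants: 3 3-(allyloxy)-5-bromo-4-hydroxybenzaldehyde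
Product: 4 2-(allyloxy)-6-bromobenzene-1,4-diol
Conditions: H2O2 (30% aq.), NaOH, THF/H2O, 0 → 20 °C, N2; Na2S2O4, then aq. HCl
Reagents that add atoms: hydrogen peroxide, OO
Why: Dakin oxidation of a para-hydroxybenzaldehyde, in which the phenoxide drives aryl migration and the aryl formate is saponified in situ, while the allyl ether and aryl bromide are inert to alkaline peroxide.

Step 3
Reactants: 4 2-(allyloxy)-6-bromobenzene-1,4-diol
Product: 5 1-(allyloxy)-3-bromo-2,5-bis(trimethylsilyloxy)benzene
Conditions: hexamethyldisilazane, THF, 65 °C; evaporate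
Reagents that add atoms: hexamethyldisilazane, C[Si](C)(C)N[Si](C)(C)C
Why: Exhaustive O-silylation of both phenols with ammonia as the only by-product, which protects the air-sensitive hydroquinone and places a silyl group on the oxygen next to bromine.

Step 4
Reactants: 5 1-(allyloxy)-3-bromo-2,5-bis(trimethylsilyloxy)benzene
Product: 8 2-(allyloxy)-4-hydroxy-6-(trimethylsilyl)phenyl trifluoromethanesulfonate, via lithium phenoxide 6 (not isolated), via bis-silyl aryl triflate 7 (not isolated)
Conditions: n-BuLi (1.1 equiv), THF, −78 °C; Tf2O, −78 → 0 °C; citric acid, MeOH, 20 °C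
Reagents that add atoms: trifluoromethanesulfonic anhydride, O=S(=O)(OS(=O)(=O)C(F)(F)F)C(F)(F)F
Why: Bromine–lithium exchange triggers a 1,3 O→C silyl shift (retro-Brook rearrangement) of only the silyl group on the oxygen beside bromine, the freed phenoxide is trapped as its triflate, and mild methanolysis should cleave the remaining aryl silyl ether while the carbon-bound silyl group, meta to both donor oxygens, resists protodesilylation.

Step 5
Reactants: 8 2-(allyloxy)-4-hydroxy-6-(trimethylsilyl)phenyl trifluoromethanesulfonate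
Product: 9 2-(allyloxy)-4-(methoxymethoxy)-6-(trimethylsilyl)phenyl trifluoromethanesulfonate
Conditions: MOMCl, iPr2NEt, CH2Cl2, 0 → 20 °C
Reagents that add atoms: chloromethyl methyl ether, COCCl
Why: Methoxymethyl ether formation on the only free phenol under amine base, conditions that do not activate the ortho-silylaryl triflate.

Step 6
Reactants: 10 3,4,5-trimethoxybenzaldehyde; 11 vinylmagnesium bromide
Product: 12 rac-1-(3,4,5-trimethoxyphenyl)prop-2-en-1-ol
Conditions: THF, 0 °C; aq. NH4Cl
Reagents that add atoms: none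
Why: Grignard addition to a non-enolisable aryl aldehyde.

Step 7
Reactants: 12 rac-1-(3,4,5-trimethoxyphenyl)prop-2-en-1-ol
Product: 13 (S)-1-(3,4,5-trimethoxyphenyl)prop-2-en-1-ol
Conditions: Candida antarctica lipase B (immobilised), vinyl acetate, tert-butyl methyl ether, 30 °C, stopped just past half conversion; chromatography
Reagents that add atoms: none
Why: Lipase-catalysed kinetic resolution by transesterification, in which the enzyme should acylate the (R)-alcohol (aryl as large and vinyl as medium substituent) and leave the (S)-alcohol, whose carbinol carbon becomes C2 of the target.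

Step 8
Reactants: 13 (S)-1-(3,4,5-trimethoxyphenyl)prop-2-en-1-ol; 14 phenyl vinyl sulfone
Product: 15 (S,E)-3-(phenylsulfonyl)-1-(3,4,5-trimethoxyphenyl)prop-2-en-1-ol
Conditions: second-generation Grubbs catalyst (5 mol%), 14 (2 equiv), 1,4-benzoquinone (10 mol%), CH2Cl2, 40 °C
Reagents that add atoms: none
Why: Olefin cross-metathesis of a terminal alkene with an electron-poor vinyl sulfone that does not homodimerise, which should give the (E)-alkene and leaves the carbinol stereocentre untouched.

Step 9
Reactants: 15 (S,E)-3-(phenylsulfonyl)-1-(3,4,5-trimethoxyphenyl)prop-2-en-1-ol; 9 2-(allyloxy)-4-(methoxymethoxy)-6-(trimethylsilyl)phenyl trifluoromethanesulfonate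
Product: 18 (2S,3S)-4-(allyloxy)-6-(methoxymethoxy)-3-[(phenylsulfonyl)methyl]-2-(3,4,5-trimethoxyphenyl)-2,3-dihydrobenzofuran, via potassium alkoxide 16 (not isolated), via 3-(allyloxy)-5-(methoxymethoxy)benzyne 17 (not isolated)
Conditions: KH (1.05 equiv), THF, 0 °C; then 9 (1.3 equiv), KF, 18-crown-6, THF, 0 → 20 °C; aq. NH4Cl
Reagents that add atoms: none
Why: Proposed new method: fluoride attack on silicon of 9 expels triflate to give aryne 17; the oxygen of alkoxide 16 adds to the aryne carbon remote from the allyloxy group (O1–C7a) and the aryl carbanion left at C3a adds to the β-carbon of the vinyl sulfone (C3–C3a), the sulfonyl-stabilised carbanion being protonated on work-up. The closest known reaction type is the aryne O-arylation/intramolecular Michael sequence by which ortho-hydroxychalcone phenoxides give 9-substituted xanthenes; an aliphatic alkoxide carrying a vinyl sulfone has not been used in this way. The dihydrofuran ring closes in the 5-exo-trig mode. C3 is set under control of the C2 centre: in the envelope-shaped transition state the C2 aryl group sits pseudo-equatorial and the sulfonyl-bearing alkene carbon turns to the opposite face, which should give the trans ring and thus (2S,3S). The step needs the alkoxide to attack the distal aryne carbon, which the inductively withdrawing allyloxy group on the carbon flanking the triple bond secures by polarising and distorting the aryne, and it needs cyclisation to outrun protonation of the aryl anion, for which the alkoxide is fully preformed (no O–H in the flask) and THF replaces more acidic solvents. Complete deprotonation also protects the γ-hydroxy vinyl sulfone from base-catalysed isomerisation to the keto sulfone.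

Step 10
Reactants: 18 (2S,3S)-4-(allyloxy)-6-(methoxymethoxy)-3-[(phenylsulfonyl)methyl]-2-(3,4,5-trimethoxyphenyl)-2,3-dihydrobenzofuran
Product: 19 (2S,3S)-4-(allyloxy)-6-(methoxymethoxy)-3-methyl-2-(3,4,5-trimethoxyphenyl)-2,3-dihydrobenzofuran
Conditions: Mg turnings (I2-activated), MeOH, 50 °C
Reagents that add atoms: none
Why: Reductive desulfonylation by electron transfer from magnesium, in which the sulfone radical anion loses benzenesulfinate and the primary carbon is reduced and protonated by methanol, turning CH2SO2Ph into the C3 methyl group without touching C2 or C3.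

Step 11
Reactants: 19 (2S,3S)-4-(allyloxy)-6-(methoxymethoxy)-3-methyl-2-(3,4,5-trimethoxyphenyl)-2,3-dihydrobenzofuran
Product: 20 (2S,3S)-5-allyl-6-(methoxymethoxy)-3-methyl-2-(3,4,5-trimethoxyphenyl)-2,3-dihydrobenzofuran-4-ol
Conditions: N,N-diethylaniline, 190 °C, sealed tube, argon
Reagents that add atoms: none
Why: Aromatic Claisen rearrangement ([3,3]-sigmatropic shift, then tautomerisation), in which C5 is the only free ortho position of O4 (the other is the ring-fusion carbon C3a), so the allyl group should arrive at C5, and the basic solvent spares the methoxymethyl ether.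

Step 12
Reactants: 20 (2S,3S)-5-allyl-6-(methoxymethoxy)-3-methyl-2-(3,4,5-trimethoxyphenyl)-2,3-dihydrobenzofuran-4-ol
Product: 21 (2S,3S)-5-allyl-6-(methoxymethoxy)-3-methyl-2-(3,4,5-trimethoxyphenyl)-2,3-dihydrobenzofuran-4-yl trifluoromethanesulfonate
Conditions: Tf2O, pyridine, CH2Cl2, 0 °C
Reagents that add atoms: trifluoromethanesulfonic anhydride, O=S(=O)(OS(=O)(=O)C(F)(F)F)C(F)(F)F
Why: O-sulfonylation of the phenol with triflic anhydride under pyridine buffering, which keeps the acid-labile methoxymethyl ether intact.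

Step 13
Reactants: 21 (2S,3S)-5-allyl-6-(methoxymethoxy)-3-methyl-2-(3,4,5-trimethoxyphenyl)-2,3-dihydrobenzofuran-4-yl trifluoromethanesulfonate
Product: 22 (2S,3S)-5-allyl-6-(methoxymethoxy)-3-methyl-2-(3,4,5-trimethoxyphenyl)-2,3-dihydrobenzofuran
Conditions: Pd(OAc)2 (5 mol%), 1,1'-bis(diphenylphosphino)ferrocene (10 mol%), HCO2H, Et3N, DMF, 70 °C
Reagents that add atoms: none
Why: Palladium-catalysed reduction of an aryl triflate with formate as hydride source (oxidative addition, decarboxylation of the formate complex, C–H reductive elimination), where the chelating bisphosphine should favour reductive elimination over alkene migration.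

Step 14
Reactants: 22 (2S,3S)-5-allyl-6-(methoxymethoxy)-3-methyl-2-(3,4,5-trimethoxyphenyl)-2,3-dihydrobenzofuran
Product: 23 (2S,3S)-5-allyl-3-methyl-2-(3,4,5-trimethoxyphenyl)-2,3-dihydrobenzofuran-6-ol
Conditions: HCl (1 M), MeOH, 40 °C
Reagents that add atoms: none
Why: Acid-catalysed acetal exchange should remove the methoxymethyl group as dimethoxymethane under conditions too mild to open the dihydrofuran ring or to cyclise the ortho-allylphenol.

**Compound list**

1 | 3-bromo-4,5-dihydroxybenzaldehyde | O=Cc1cc(O)c(O)c(Br)c1 | starting material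
2 | allyl bromide | C=CCBr | starting material
3 | 3-(allyloxy)-5-bromo-4-hydroxybenzaldehyde | C=CCOc1cc(C=O)cc(Br)c1O | intermediate
4 | 2-(allyloxy)-6-bromobenzene-1,4-diol | C=CCOc1cc(O)cc(Br)c1O | intermediate
5 | 1-(allyloxy)-3-bromo-2,5-bis(trimethylsilyloxy)benzene | C=CCOc1cc(O[Si](C)(C)C)cc(Br)c1O[Si](C)(C)C | intermediate
6 | lithium 2-(allyloxy)-6-(trimethylsilyl)-4-(trimethylsilyloxy)phenoxide | [Li+].[O-]c1c(OCC=C)cc(O[Si](C)(C)C)cc1[Si](C)(C)C | intermediate
7 | 2-(allyloxy)-6-(trimethylsilyl)-4-(trimethylsilyloxy)phenyl trifluoromethanesulfonate | C=CCOc1cc(O[Si](C)(C)C)cc([Si](C)(C)C)c1OS(=O)(=O)C(F)(F)F | intermediate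
8 | 2-(allyloxy)-4-hydroxy-6-(trimethylsilyl)phenyl trifluoromethanesulfonate | C=CCOc1cc(O)cc([Si](C)(C)C)c1OS(=O)(=O)C(F)(F)F | intermediate
9 | 2-(allyloxy)-4-(methoxymethoxy)-6-(trimethylsilyl)phenyl trifluoromethanesulfonate | C=CCOc1cc(OCOC)cc([Si](C)(C)C)c1OS(=O)(=O)C(F)(F)F | intermediate
10 | 3,4,5-trimethoxybenzaldehyde | COc1cc(C=O)cc(OC)c1OC | starting material
11 | vinylmagnesium bromide | C=C[Mg]Br | starting material
12 | rac-1-(3,4,5-trimethoxyphenyl)prop-2-en-1-ol | C=CC(O)c1cc(OC)c(OC)c(OC)c1 | intermediate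
13 | (S)-1-(3,4,5-trimethoxyphenyl)prop-2-en-1-ol | O[C@H](c1cc(OC)c(OC)c(OC)c1)C=C | intermediate
14 | phenyl vinyl sulfone | C=CS(=O)(=O)c1ccccc1 | starting material
15 | (S,E)-3-(phenylsulfonyl)-1-(3,4,5-trimethoxyphenyl)prop-2-en-1-ol | O[C@H](c1cc(OC)c(OC)c(OC)c1)/C=C/S(=O)(=O)c1ccccc1 | intermediate
16 | potassium (S,E)-3-(phenylsulfonyl)-1-(3,4,5-trimethoxyphenyl)prop-2-en-1-olate | [K+].[O-][C@H](c1cc(OC)c(OC)c(OC)c1)/C=C/S(=O)(=O)c1ccccc1 | intermediate
17 | 3-(allyloxy)-5-(methoxymethoxy)benzyne | C=CCOC1=CC(OCOC)=CC#C1 | intermediate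
18 | (2S,3S)-4-(allyloxy)-6-(methoxymethoxy)-3-[(phenylsulfonyl)methyl]-2-(3,4,5-trimethoxyphenyl)-2,3-dihydrobenzofuran | C=CCOc1cc(OCOC)cc2c1[C@H](CS(=O)(=O)c1ccccc1)[C@@H](c1cc(OC)c(OC)c(OC)c1)O2 | intermediate
19 | (2S,3S)-4-(allyloxy)-6-(methoxymethoxy)-3-methyl-2-(3,4,5-trimethoxyphenyl)-2,3-dihydrobenzofuran | C=CCOc1cc(OCOC)cc2c1[C@H](C)[C@@H](c1cc(OC)c(OC)c(OC)c1)O2 | intermediate
20 | (2S,3S)-5-allyl-6-(methoxymethoxy)-3-methyl-2-(3,4,5-trimethoxyphenyl)-2,3-dihydrobenzofuran-4-ol | C=CCc1c(O)c2c(cc1OCOC)O[C@H](c1cc(OC)c(OC)c(OC)c1)[C@H]2C | intermediate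
21 | (2S,3S)-5-allyl-6-(methoxymethoxy)-3-methyl-2-(3,4,5-trimethoxyphenyl)-2,3-dihydrobenzofuran-4-yl trifluoromethanesulfonate | C=CCc1c(OS(=O)(=O)C(F)(F)F)c2c(cc1OCOC)O[C@H](c1cc(OC)c(OC)c(OC)c1)[C@H]2C | intermediate
22 | (2S,3S)-5-allyl-6-(methoxymethoxy)-3-methyl-2-(3,4,5-trimethoxyphenyl)-2,3-dihydrobenzofuran | C=CCc1cc2c(cc1OCOC)O[C@H](c1cc(OC)c(OC)c(OC)c1)[C@H]2C | intermediate
23 | (2S,3S)-5-allyl-3-methyl-2-(3,4,5-trimethoxyphenyl)-2,3-dihydrobenzofuran-6-ol (CNP0286233.1) | C=CCc1cc2c(cc1O)O[C@H](c1cc(OC)c(OC)c(OC)c1)[C@H]2C | target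

**Step count and risks**

Total: 14 steps. Longest linear sequence: 11 steps (1–5, then 9–14); the sulfone branch (6–8) joins at step 9.

Most likely to fail:

1. Step 9 (new method). The alkoxide may be lost to intermolecular oxa-Michael addition or to isomerisation, the aryl anion may be protonated before it reaches the alkene, or the ring may close with poor trans selectivity. The fallback uses known chemistry (Mitsunobu etherification, then aryl radical cyclisation), sets out from racemic alcohol 12 and sulfone 14, and comes back at 22.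
   - The lipase step leaves (R)-1-(3,4,5-trimethoxyphenyl)allyl acetate F1, which K2CO3 in MeOH converts into (R)-1-(3,4,5-trimethoxyphenyl)prop-2-en-1-ol F2.
   - Cross-metathesis with 14 as in step 8 gives (R,E)-3-(phenylsulfonyl)-1-(3,4,5-trimethoxyphenyl)prop-2-en-1-ol F3.
   - Mitsunobu reaction (PPh3, diisopropyl azodicarboxylate, THF) with 2-iodo-5-(methoxymethoxy)phenol F4 (from 3-(methoxymethoxy)phenol, I2, NaHCO3) should invert the carbinol centre and give 1-iodo-4-(methoxymethoxy)-2-{[(S,E)-3-(phenylsulfonyl)-1-(3,4,5-trimethoxyphenyl)allyl]oxy}benzene F5.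
   - Bu3SnH and azobisisobutyronitrile in toluene at 80 °C should close the ring by 5-exo-trig addition of the aryl radical to the vinyl sulfone, giving (2S,3S)-6-(methoxymethoxy)-3-[(phenylsulfonyl)methyl]-2-(3,4,5-trimethoxyphenyl)-2,3-dihydrobenzofuran F6.
   - Mg in MeOH gives (2S,3S)-6-(methoxymethoxy)-3-methyl-2-(3,4,5-trimethoxyphenyl)-2,3-dihydrobenzofuran F7.
   - NBS in MeCN at 0 °C should brominate C5, para to O1 and ortho to O6, giving (2S,3S)-5-bromo-6-(methoxymethoxy)-3-methyl-2-(3,4,5-trimethoxyphenyl)-2,3-dihydrobenzofuran F8.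
   - Stille coupling with allyltributylstannane (Pd(PPh3)4, DMF, 90 °C) gives 22. This path needs no oxygen at C4 and replaces steps 9–13.

2. Step 13. The terminal alkene may migrate into conjugation through a palladium hydride, the aryl–palladium species may add to the neighbouring allyl group, or oxidative addition to the doubly ortho-substituted triflate may stall. The fallback sets out from triflate 21 and comes back at 22. Miyaura borylation (PdCl2, 1,1'-bis(diphenylphosphino)ferrocene, bis(pinacolato)diboron, KOAc, dioxane, 90 °C) gives 2-[(2S,3S)-5-allyl-6-(methoxymethoxy)-3-methyl-2-(3,4,5-trimethoxyphenyl)-2,3-dihydrobenzofuran-4-yl]-4,4,5,5-tetramethyl-1,3,2-dioxaborolane F9. Base-promoted protodeboronation (KOH, aqueous dioxane, 80 °C), which is fast for an electron-rich arylboronate with two ortho substituents, then gives 22 without passing through a palladium hydride.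

3. Step 1. Allylation may take place at the wrong oxygen or twice. The fallback sets out from 1 and comes back at 3. Selective alkylation of the more acidic 4-hydroxyl (4-methoxybenzyl chloride, NaHCO3, NaI, DMF, 40 °C) gives 3-bromo-5-hydroxy-4-[(4-methoxybenzyl)oxy]benzaldehyde F10. Allylation of the remaining phenol with 2 (K2CO3, DMF) gives 3-(allyloxy)-5-bromo-4-[(4-methoxybenzyl)oxy]benzaldehyde F11. 2,3-Dichloro-5,6-dicyano-1,4-benzoquinone in CH2Cl2/H2O removes the 4-methoxybenzyl group and gives 3.

**Further compounds**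

F1 | step 9 | (R)-1-(3,4,5-trimethoxyphenyl)allyl acetate | CC(=O)O[C@@H](c1cc(OC)c(OC)c(OC)c1)C=C
F2 | step 9 | (R)-1-(3,4,5-trimethoxyphenyl)prop-2-en-1-ol | O[C@@H](c1cc(OC)c(OC)c(OC)c1)C=C
F3 | step 9 | (R,E)-3-(phenylsulfonyl)-1-(3,4,5-trimethoxyphenyl)prop-2-en-1-ol | O[C@@H](c1cc(OC)c(OC)c(OC)c1)/C=C/S(=O)(=O)c1ccccc1
F4 | step 9 | 2-iodo-5-(methoxymethoxy)phenol | COCOc1ccc(I)c(O)c1
F5 | step 9 | 1-iodo-4-(methoxymethoxy)-2-{[(S,E)-3-(phenylsulfonyl)-1-(3,4,5-trimethoxyphenyl)allyl]oxy}benzene | COCOc1ccc(I)c(c1)O[C@H](c1cc(OC)c(OC)c(OC)c1)/C=C/S(=O)(=O)c1ccccc1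
F6 | step 9 | (2S,3S)-6-(methoxymethoxy)-3-[(phenylsulfonyl)methyl]-2-(3,4,5-trimethoxyphenyl)-2,3-dihydrobenzofuran | COCOc1ccc2c(c1)O[C@H](c1cc(OC)c(OC)c(OC)c1)[C@H]2CS(=O)(=O)c1ccccc1
F7 | step 9 | (2S,3S)-6-(methoxymethoxy)-3-methyl-2-(3,4,5-trimethoxyphenyl)-2,3-dihydrobenzofuran | COCOc1ccc2c(c1)O[C@H](c1cc(OC)c(OC)c(OC)c1)[C@H]2C
F8 | step 9 | (2S,3S)-5-bromo-6-(methoxymethoxy)-3-methyl-2-(3,4,5-trimethoxyphenyl)-2,3-dihydrobenzofuran | Brc1cc2c(cc1OCOC)O[C@H](c1cc(OC)c(OC)c(OC)c1)[C@H]2C
F9 | step 13 | 2-[(2S,3S)-5-allyl-6-(methoxymethoxy)-3-methyl-2-(3,4,5-trimethoxyphenyl)-2,3-dihydrobenzofuran-4-yl]-4,4,5,5-tetramethyl-1,3,2-dioxaborolane | C=CCc1c(B3OC(C)(C)C(C)(C)O3)c2c(cc1OCOC)O[C@H](c1cc(OC)c(OC)c(OC)c1)[C@H]2C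
F10 | step 1 | 3-bromo-5-hydroxy-4-[(4-methoxybenzyl)oxy]benzaldehyde | COc1ccc(COc2c(O)cc(C=O)cc2Br)cc1
F11 | step 1 | 3-(allyloxy)-5-bromo-4-[(4-methoxybenzyl)oxy]benzaldehyde | COc1ccc(COc2c(OCC=C)cc(C=O)cc2Br)cc1
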